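## The problem

1. Target 16 is tricin (rings A and C: 5,7-dihydroxychromen-4-one; ring B: the 3',5'-dimethoxy-4'-oxyphenyl group on C2). Its O4' is bound to C8 of a chain C7–C8–C9, where C7 is a benzylic carbinol on the 4-hydroxyphenyl ring D and C9 is a primary carbinol.
2. None of the rings resists closure; the difficulty sits in the three adjacent atoms O4', C8 and C7.
3. The O4'–C8 bond joins a secondary, β-oxygenated carbon to a phenol oxygen that is flanked by two methoxy groups and drained by the pyranone. That oxygen is a poor partner for substitution at an ordinary secondary alcohol derivative.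
4. C7 and C8 are the only stereocentres, (7R,8R), the threo series. Nothing else in the molecule can control them, so the absolute sense must come from a reagent and the relative sense from the way the two centres are made together.
5. C7–OH is para-hydroxybenzylic: acid, strong base or heat ionise it to a benzylic cation or a quinone methide of ring D, which erases C7. This centre should therefore appear late and be unmasked under neutral conditions.
6. The three phenols (acidity O7–H > O4'–H > chelated O5–H) must be told apart, and the ring C carbonyl rules out strong hydride donors and hard Lewis acids late in the route.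
7. The feature that opens the plan is that C8 lies between two oxygen-bearing carbons. When C7 is raised to the aryl ketone conjugated with ring D and C9 to an ester, three things follow:
   - C8–H becomes the central C–H of a 2-aryloxy-1,3-dicarbonyl unit, acidic and configurationally labile.
   - C8 becomes an activated electrophilic site for O4'.
   - C7 becomes the kind of aryl ketone that bifunctional ruthenium hydride catalysts recognise.

## Retrosynthesis

**16 ⇒ 15.** The two O–CH2Ph bonds are cut, at O7 of ring A and at O4 of ring D. Hydrogenolysis is the one unmasking that is neither acidic nor basic, which the para-hydroxybenzylic C7–OH demands. The ring D benzyl group also closes the quinone methide channel in all earlier steps. O5–H stays free throughout because its hydrogen bond to the C4 carbonyl already masks it. The forward step must spare C7–OH and the C2=C3 bond.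

**15 ⇒ 13.** The two C9–H bonds are cut, which returns C9 to the ester level. The ester is what makes the next cut possible, so it is a working part of the plan and not a detour. An α-aryloxy-β-hydroxy ester yields to a mild borohydride, which a flavone tolerates. The forward step must not open a retro-aldol or epimerisation path.

**13 ⇒ 11 (key).**
- Cut: the C7–H bond, and with it the fixed configuration at C8.
- Neighbouring cuts: C7–C8 (aldol) and O4'–C8 (displacement at the alcohol level) need stoichiometric chirality or an enantiopure electrophile with the correct sense of inversion.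
- This cut asks only for a racemate that racemises by itself.
- Simplification: precursor 11 holds no stereochemical information, while 13 holds both centres of the target.
- Demand on the forward reaction: one catalyst must choose a face of C7 and one of two rapidly interconverting C8 enantiomers, and must ignore the ring C carbonyl.

**11 ⇒ 7 + 10.** The O4'–C8 bond is cut. At the dicarbonyl oxidation level C8 is doubly activated for substitution, which offsets the hindrance of O4'. Because C8 is labile, inversion or retention is irrelevant. The cut is convergent and divides the 42 carbons into pieces of 24 and 18. The forward step must select O4' over the chelated O5.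

**10 ⇒ 9.** The C8–Cl bond is cut. The enol of 9 is the only nucleophilic carbon, so one electrophilic chlorination suffices.

**7 ⇒ 6.** The O7–CH2Ph bond is cut. O7–H is the most acidic and least hindered phenol of 6, so a single equivalent of base and alkylating agent should find it. O4' needs no protecting group, because the side chain itself will occupy it.

**6 ⇒ 2 + 3.** The C4–C4a and O1–C2 bonds of ring C are cut. Symmetrical 3 offers three equivalent carbons, so no regiochemical question arises. The β-keto ester 2 supplies C2, C3, C4 and ring B in one piece, through ketene 4 and diketone 5. One thermal operation replaces the usual sequence of acylation, rearrangement and acid cyclisation, with no protecting group.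

**9 ⇒ 8 and 2 ⇒ 1.** The CH2–CO2Et bond is cut in each. Both halves of the target thus come from the same operation, ethoxycarbonylation of a commercial acetophenone.

## Roads not taken

**Alternative 1:** the most obvious cut is O4'–C8 at the alcohol oxidation level, with the stereocentres bought beforehand.
- Forward route: cinnamate A1 would undergo Sharpless asymmetric dihydroxylation (K2OsO2(OH)4, (DHQD)2PHAL, K3Fe(CN)6) to the threo diol A2. Its C8 hydroxyl would be activated (sulfonate or Mitsunobu) and displaced by phenol 7.
- Stereochemical flaw: syn addition to an E alkene gives threo, and the displacement inverts C8. The product is therefore the erythro ether A3, the wrong diastereomer.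
- Cost of repair: reaching 13 would need a further inversion. The other way is a Z alkene, a substrate class that this dihydroxylation handles with lower selectivity.
- Mechanistic flaw: a hindered, weakly nucleophilic phenoxide meets a secondary carbon that carries an acidic α-hydrogen and a β-oxygen, so elimination competes.
- Comparison: the chosen plan forms the same bond where configuration does not matter and reaches 13 in fewer operations.

**Alternative 2:** cut C7–C8.
- Forward route: phenol 7 would be O-alkylated to the glycolate imide A4, which carries the (S)-4-benzyloxazolidinone. An Evans syn aldol reaction (Bu2BOTf, Et3N) with aldehyde A5 would give adduct A6 in the correct (2S,3R) threo series. Reductive removal of the auxiliary would lead to 15.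
- Standing: this is the strongest competitor and is of similar length.
- Lewis acid demand: Bu2BOTf would first be consumed by the O5–H/C4=O chelate and the pyranone carbonyl. O5 would then need protection and release, two more steps.
- Enolate and solubility: the boron enolate carries a crowded 2,6-dimethoxyaryloxy group, and a flavone must stay dissolved at low temperature.
- Auxiliary: it is stoichiometric, and its hydride cleavage on a hindered imide competes with attack at the ring carbamate.
- Comparison: the chosen plan draws both centres from a few mole percent of catalyst and needs no cryogenic step.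

**Alternative 3:** the biomimetic cut, O4'–C8 by radical coupling.
- Forward route: tricin 6 and p-coumaryl alcohol A7 would be oxidised together (Ag2O, or peroxidase and H2O2). The O4' radical and the C8 radical would couple to quinone methide A8, and water would add at C7 to give A9.
- Standing: this is the shortest conceivable route.
- Flaw: C8 is formed in a radical–radical coupling with no chiral information, and water adds to either face of the planar quinone methide, so A9 is a mixture of all four stereoisomers.
- Second flaw: A7 is oxidised more easily than 6 and would mainly couple with itself.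
- Comparison: the single enantiomer could be obtained only by separation. The chosen plan keeps the idea of joining intact tricin to a C6–C3 unit through O4' but replaces the uncontrolled trapping by a catalyst-controlled reduction.

Key step: step 7

Assumption: the SMILES is read as (7R,8R), the threo diastereomer (C7 benzylic carbinol, C8 aryloxy methine, C9 CH2OH; in the esters C2 = C8 and C3 = C7). Compounds 1, 3 and 8 are taken as commercial.

## Route

Step 1
Reactants: 1 acetosyringone [1-(4-hydroxy-3,5-dimethoxyphenyl)ethan-1-one]
Product: 2 ethyl 3-(4-hydroxy-3,5-dimethoxyphenyl)-3-oxopropanoate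
Conditions: NaH (3.5 equiv), (EtO)2CO, THF, reflux; then aq HCl
Reagents that add atoms: diethyl carbonate, CCOC(=O)OCC
Why: Crossed Claisen condensation: NaH forms the phenoxide and then the methyl ketone enolate, which is C-ethoxycarbonylated by the non-enolisable carbonate. Irreversible deprotonation of the β-keto ester drives the reaction, and any O-carbonate formed at the phenoxide is reversible under the ethoxide present.

Step 2
Reactants: 2 ethyl 3-(4-hydroxy-3,5-dimethoxyphenyl)-3-oxopropanoate; 3 phloroglucinol (benzene-1,3,5-triol)
Product: 6 tricin [5,7-dihydroxy-2-(4-hydroxy-3,5-dimethoxyphenyl)-4H-chromen-4-one], via aroylketene 4 (not isolated), via diketone 5 (not isolated)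
Conditions: neat melt, 240 °C (microwave or metal bath), argon, 10–15 min
Reagents that add atoms: none
Why: Mentzer thermal flavone synthesis: 2 loses ethanol to aroylketene 4, which C-acylates the very electron-rich 3 to diketone 5. An ortho hydroxyl then adds to the aryl ketone and water is lost (6-membered ring C, O1–C2 closure). Without acid the coumarin (Pechmann) channel is not opened, and the symmetry of 3 removes any regiochemical issue.

Step 3
Reactants: 6 tricin
Product: 7 7-O-benzyltricin [7-(benzyloxy)-5-hydroxy-2-(4-hydroxy-3,5-dimethoxyphenyl)-4H-chromen-4-one]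
Conditions: BnBr (1.05 equiv), K2CO3 (1.0 equiv), DMF, 0 °C to rt
Reagents that add atoms: benzyl bromide, BrCc1ccccc1
Why: Williamson etherification under acidity control: O7–H is a vinylogous carboxylic acid and unhindered, so one equivalent of base places the charge there. O4'–H is flanked by two methoxy groups and O5–H is chelated to C4=O.

Step 4
Reactants: 8 4'-(benzyloxy)acetophenone [1-[4-(benzyloxy)phenyl]ethan-1-one]
Product: 9 ethyl 3-[4-(benzyloxy)phenyl]-3-oxopropanoate
Conditions: NaH (2.5 equiv), (EtO)2CO, THF, reflux; then aq HCl
Reagents that add atoms: diethyl carbonate, CCOC(=O)OCC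
Why: Crossed Claisen condensation as in step 1. The benzyl ether is inert to the base, and enolate formation from the product makes the reaction irreversible.

Step 5
Reactants: 9 ethyl 3-[4-(benzyloxy)phenyl]-3-oxopropanoate
Product: 10 ethyl (±)-3-[4-(benzyloxy)phenyl]-2-chloro-3-oxopropanoate
Conditions: SO2Cl2 (1.0 equiv), CH2Cl2, 0 °C to rt
Reagents that add atoms: sulfuryl chloride, O=S(=O)(Cl)Cl
Why: Electrophilic α-chlorination of the enol of a β-keto ester. The enol is far more nucleophilic than acyl-deactivated ring D, and one equivalent of reagent limits dichlorination.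

Step 6
Reactants: 7 7-O-benzyltricin; 10 ethyl (±)-3-[4-(benzyloxy)phenyl]-2-chloro-3-oxopropanoate
Product: 11 ethyl (±)-3-[4-(benzyloxy)phenyl]-2-{4-[7-(benzyloxy)-5-hydroxy-4-oxo-4H-chromen-2-yl]-2,6-dimethoxyphenoxy}-3-oxopropanoate
Conditions: K2CO3 (1.5 equiv), DMF, rt to 50 °C; then pH 4 buffer
Reagents that add atoms: none
Why: Williamson-type SN2 at a carbon flanked by two carbonyl groups, the known way to 2-aryloxy-β-keto esters; this activation compensates for the hindrance at O4'. Both ortho positions and the para position of ring B are blocked, so only O-alkylation is possible, and the chelated O5–H does not compete. The new centre C8 is formed racemic on purpose.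

Step 7
Reactants: 11 ethyl (±)-3-[4-(benzyloxy)phenyl]-2-{4-[7-(benzyloxy)-5-hydroxy-4-oxo-4H-chromen-2-yl]-2,6-dimethoxyphenoxy}-3-oxopropanoate
Product: 13 ethyl (2S,3R)-3-[4-(benzyloxy)phenyl]-2-{4-[7-(benzyloxy)-5-hydroxy-4-oxo-4H-chromen-2-yl]-2,6-dimethoxyphenoxy}-3-hydroxypropanoate, via chelated enol 12 (not isolated)
Conditions: RuCl[(S,S)-TsDPEN](p-cymene) (2 mol %), HCO2H/Et3N (5:2), CH2Cl2, 30 °C
Reagents that add atoms: none
Why: Noyori–Ikariya asymmetric transfer hydrogenation run as a dynamic kinetic resolution; the closest known reaction type is the conversion of racemic 2-alkoxy-3-aryl-3-oxopropanoates into syn-2-alkoxy-3-hydroxy esters by the same catalyst family. Formate converts the precatalyst into the hydride RuH[(S,S)-TsDPEN](p-cymene), which hands Ru–H to C7 and N–H to the carbonyl oxygen in a six-membered outer-sphere transition state and is regenerated with loss of CO2. In the buffered amine medium (R)-11 and (S)-11 interconvert through the achiral chelated enol 12 faster than either is reduced, because C8–H stands between the ketone, the ester and the aryloxy oxygen, so the whole racemate can drain through the faster channel (Curtin–Hammett situation). C7 is set by the catalyst: the CH–π contact between p-cymene and ring D fixes the orientation of the aryl ketone, and the (S,S) ligand delivers hydride in the sense that turns acetophenone into (S)-1-phenylethanol, here the Si face of C7, which reads 7R (3R in the ester) because C8 outranks ring D. C8 is set by matching within that transition state: only (S)-11 can hold the C8–O4' bond antiperiplanar to the incoming hydride (polar Felkin–Anh arrangement) while its small C8–H, not the ester, points at the catalyst, which should give the syn, that is threo, (2S,3R) ester. No ring is closed. The step needs chemoselectivity for the ring D ketone, secured because the ring C carbonyl is a chelated vinylogous ester of low electrophilicity and the ester and benzyl ethers do not respond to this hydride; it also needs racemisation to outrun reduction, secured by the 1,3-dicarbonyl acidity of C8–H. Product 13 is no longer a 1,3-dicarbonyl compound, so C8 is frozen once C7 is reduced.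

Step 8
Reactants: 13 ethyl (2S,3R)-3-[4-(benzyloxy)phenyl]-2-{4-[7-(benzyloxy)-5-hydroxy-4-oxo-4H-chromen-2-yl]-2,6-dimethoxyphenoxy}-3-hydroxypropanoate
Product: 15 7-(benzyloxy)-2-(4-{[(1R,2R)-1-[4-(benzyloxy)phenyl]-1,3-dihydroxypropan-2-yl]oxy}-3,5-dimethoxyphenyl)-5-hydroxy-4H-chromen-4-one, via hydroxy aldehyde 14 (not isolated)
Conditions: NaBH4 (excess), THF/H2O (3:1), 0 °C to rt; then aq NH4Cl
Reagents that add atoms: none
Why: Borohydride reduction of an activated ester: the α-aryloxy group and the neighbouring C7 alkoxyborohydride make this ester reducible by NaBH4 through aldehyde 14, as is standard for arylglycerol β-aryl ether esters. The flavone carbonyl, further deactivated as the O5 chelate, is inert to this reagent. No bond at C7 or C8 is touched; the C8 descriptor changes from S to R only because CH2OH ranks below C7.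

Step 9
Reactants: 15 7-(benzyloxy)-2-(4-{[(1R,2R)-1-[4-(benzyloxy)phenyl]-1,3-dihydroxypropan-2-yl]oxy}-3,5-dimethoxyphenyl)-5-hydroxy-4H-chromen-4-one
Product: 16 2-(4-{[(1R,2R)-1,3-dihydroxy-1-(4-hydroxyphenyl)propan-2-yl]oxy}-3,5-dimethoxyphenyl)-5,7-dihydroxy-4H-chromen-4-one (target, CNP0133235.3)
Conditions: H2 (1 atm), Pd/C (10 wt %), THF/MeOH, rt, stopped after uptake of two equivalents
Reagents that add atoms: none
Why: Catalytic hydrogenolysis of two aryl benzyl ethers. In neutral solvent these cleave faster than the secondary benzylic C7–OH or the conjugated C2=C3 bond is attacked. The absence of acid and base keeps the newly freed para-hydroxybenzylic alcohol from ionising, so C7 and C8 are retained.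

## Compound list

1 | acetosyringone | CC(=O)c1cc(OC)c(O)c(OC)c1 | starting material
2 | ethyl 3-(4-hydroxy-3,5-dimethoxyphenyl)-3-oxopropanoate | CCOC(=O)CC(=O)c1cc(OC)c(O)c(OC)c1 | intermediate
3 | phloroglucinol | Oc1cc(O)cc(O)c1 | starting material
4 | (4-hydroxy-3,5-dimethoxybenzoyl)ketene (not isolated) | O=C=CC(=O)c1cc(OC)c(O)c(OC)c1 | intermediate
5 | 1-(4-hydroxy-3,5-dimethoxyphenyl)-3-(2,4,6-trihydroxyphenyl)propane-1,3-dione (not isolated) | COc1cc(C(=O)CC(=O)c2c(O)cc(O)cc2O)cc(OC)c1O | intermediate
6 | tricin | COc1cc(-c2cc(=O)c3c(O)cc(O)cc3o2)cc(OC)c1O | intermediate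
7 | 7-O-benzyltricin | COc1cc(-c2cc(=O)c3c(O)cc(OCc4ccccc4)cc3o2)cc(OC)c1O | intermediate
8 | 4'-(benzyloxy)acetophenone | CC(=O)c1ccc(OCc2ccccc2)cc1 | starting material
9 | ethyl 3-[4-(benzyloxy)phenyl]-3-oxopropanoate | CCOC(=O)CC(=O)c1ccc(OCc2ccccc2)cc1 | intermediate
10 | ethyl (±)-3-[4-(benzyloxy)phenyl]-2-chloro-3-oxopropanoate | CCOC(=O)C(Cl)C(=O)c1ccc(OCc2ccccc2)cc1 | intermediate
11 | racemic 2-aryloxy-β-keto ester | COc1cc(-c2cc(=O)c3c(O)cc(OCc4ccccc4)cc3o2)cc(OC)c1OC(C(=O)OCC)C(=O)c1ccc(OCc2ccccc2)cc1 | intermediate
12 | chelated (E)-enol of 11 (not isolated) | COc1cc(-c2cc(=O)c3c(O)cc(OCc4ccccc4)cc3o2)cc(OC)c1O/C(C(=O)OCC)=C(/O)c1ccc(OCc2ccccc2)cc1 | intermediate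
13 | (2S,3R)-syn hydroxy ester | COc1cc(-c2cc(=O)c3c(O)cc(OCc4ccccc4)cc3o2)cc(OC)c1O[C@H](C(=O)OCC)[C@H](O)c1ccc(OCc2ccccc2)cc1 | intermediate
14 | (2S,3R)-hydroxy aldehyde (not isolated) | COc1cc(-c2cc(=O)c3c(O)cc(OCc4ccccc4)cc3o2)cc(OC)c1O[C@H](C=O)[C@H](O)c1ccc(OCc2ccccc2)cc1 | intermediate
15 | (7R,8R)-diol, 7-O- and ring D O-benzyl ether | COc1cc(-c2cc(=O)c3c(O)cc(OCc4ccccc4)cc3o2)cc(OC)c1O[C@H](CO)[C@H](O)c1ccc(OCc2ccccc2)cc1 | intermediate
16 | (7R,8R)-tricin 4'-O-[β-(4-hydroxyphenyl)glyceryl] ether | COc1cc(-c2cc(=O)c3c(O)cc(O)cc3o2)cc(OC)c1O[C@H](CO)[C@H](O)c1ccc(O)cc1 | target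

## Step count and least certain steps

Total step count: 9. Longest linear sequence: 7 steps (1, 2, 3, 6, 7, 8, 9) from acetosyringone; steps 4 and 5 form the short branch.

**Step 7 (key step).**
- Risk: the most likely failure is erosion or reversal of the syn/anti preference. The bulky 2,6-dimethoxyaryloxy group differs from the small alkoxy groups for which the syn outcome is known.
- Further risks: turnover may be slow at the electron-rich ring D ketone, and the O5–H/C4=O chelate may bind to ruthenium.
- What is secure: the facial choice at C7 rests on aryl ketone recognition and is the safer half.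
- Fallback: it applies if the anti channel wins and uses that channel. From 11, the enantiomeric catalyst RuCl[(R,R)-TsDPEN](p-cymene) should give the anti (2S,3S)-hydroxy ester F1, in which C8 is already correct. Mitsunobu inversion at C7 (4-nitrobenzoic acid, PPh3, DIAD) should give the (2S,3R)-4-nitrobenzoate F2, and ethanolysis (K2CO3, EtOH, 0 °C) comes back to the route at 13.

**Step 6.**
- Risk: proton transfer from the acidic chloride 10 to the phenoxide can park both partners as an unreactive pair.
- Further risks: attack of the phenoxide at chlorine or at the ketone (acyl transfer) can consume material.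
- Fallback: it makes the same bond under neutral conditions with inverted polarity logic. From 9, diazo transfer (4-acetamidobenzenesulfonyl azide, Et3N, MeCN) gives the diazo keto ester F3. Carbenoid O–H insertion into O4'–H of 7 (Rh2(OAc)4, 1,2-dichloroethane, 80 °C) comes back at 11; the chelated O5–H is a poor donor toward the carbenoid.

**Step 8.**
- Risk: the mildly basic borohydride medium may allow retro-aldol cleavage at C7–C8 or epimerisation at C8 before the ester is consumed.
- Further risk: long reaction times invite slow conjugate reduction of ring C.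
- Fallback: it blocks the retro-aldol path first. From 13, silylation of C7–OH (Et3SiCl, imidazole, DMF; the chelated O5–H is left alone) gives the triethylsilyl ether F4. Reduction in a non-protic medium (LiBH4, THF, 0 °C) gives the silylated primary alcohol F5, and buffered fluoride (Bu4NF, AcOH, THF) comes back at 15.

**Step 9.**
- Risk: over-reduction, that is hydrogenolysis of the C7–OH bond once ring D carries a free phenol, or saturation of C2=C3.
- Fallback: it removes the benzyl groups before any benzylic alcohol exists. From 11, hydrogenolysis (H2, Pd/C, THF) gives the debenzylated racemic keto ester F6. The conditions of step 7 give the (2S,3R)-hydroxy ester F7; the acidic formate medium keeps ring D protonated and the ketone reactive. The conditions of step 8 then come back at 16.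

**Step 2.**
- Risk: the free O4'–H of 2 may trap ketene 4 of another molecule, which leads to oligomerisation. Decomposition at 240 °C may lower the return.
- Fallback: it avoids the free phenol in the melt. From 3, the same Mentzer condensation with commercial ethyl 3-oxo-3-(3,4,5-trimethoxyphenyl)propanoate F8 gives 5,7-dihydroxy-3',4',5'-trimethoxyflavone F9. Regioselective cleavage of the central O4'–CH3 bond (AlCl3, CH2Cl2) comes back at 6. That methoxy group is twisted out of plane, flanked by two chelating oxygens and para to the pyranone, the known selectivity for 3,4,5-trimethoxyaryl carbonyl compounds.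

## Further compounds

F1 | step 7 | ethyl (2S,3S)-3-[4-(benzyloxy)phenyl]-2-{4-[7-(benzyloxy)-5-hydroxy-4-oxo-4H-chromen-2-yl]-2,6-dimethoxyphenoxy}-3-hydroxypropanoate | COc1cc(-c2cc(=O)c3c(O)cc(OCc4ccccc4)cc3o2)cc(OC)c1O[C@H](C(=O)OCC)[C@@H](O)c1ccc(OCc2ccccc2)cc1
F2 | step 7 | (2S,3R)-3-O-(4-nitrobenzoyl) derivative of 13 | COc1cc(-c2cc(=O)c3c(O)cc(OCc4ccccc4)cc3o2)cc(OC)c1O[C@H](C(=O)OCC)[C@H](OC(=O)c1ccc(cc1)[N+](=O)[O-])c1ccc(OCc2ccccc2)cc1
F3 | step 6 | ethyl 3-[4-(benzyloxy)phenyl]-2-diazo-3-oxopropanoate | CCOC(=O)C(=[N+]=[N-])C(=O)c1ccc(OCc2ccccc2)cc1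
F4 | step 8 | (2S,3R)-3-O-triethylsilyl ether of 13 | COc1cc(-c2cc(=O)c3c(O)cc(OCc4ccccc4)cc3o2)cc(OC)c1O[C@H](C(=O)OCC)[C@H](O[Si](CC)(CC)CC)c1ccc(OCc2ccccc2)cc1
F5 | step 8 | (7R,8R)-7-O-triethylsilyl ether of 15 | COc1cc(-c2cc(=O)c3c(O)cc(OCc4ccccc4)cc3o2)cc(OC)c1O[C@H](CO)[C@H](O[Si](CC)(CC)CC)c1ccc(OCc2ccccc2)cc1
F6 | step 9 | ethyl (±)-2-[4-(5,7-dihydroxy-4-oxo-4H-chromen-2-yl)-2,6-dimethoxyphenoxy]-3-(4-hydroxyphenyl)-3-oxopropanoate | COc1cc(-c2cc(=O)c3c(O)cc(O)cc3o2)cc(OC)c1OC(C(=O)OCC)C(=O)c1ccc(O)cc1
F7 | step 9 | ethyl (2S,3R)-2-[4-(5,7-dihydroxy-4-oxo-4H-chromen-2-yl)-2,6-dimethoxyphenoxy]-3-hydroxy-3-(4-hydroxyphenyl)propanoate | COc1cc(-c2cc(=O)c3c(O)cc(O)cc3o2)cc(OC)c1O[C@H](C(=O)OCC)[C@H](O)c1ccc(O)cc1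
F8 | step 2 | ethyl 3-oxo-3-(3,4,5-trimethoxyphenyl)propanoate | CCOC(=O)CC(=O)c1cc(OC)c(OC)c(OC)c1
F9 | step 2 | 5,7-dihydroxy-2-(3,4,5-trimethoxyphenyl)-4H-chromen-4-one | COc1cc(-c2cc(=O)c3c(O)cc(O)cc3o2)cc(OC)c1OC
A1 | alternative 1 | ethyl (E)-3-[4-(benzyloxy)phenyl]prop-2-enoate | CCOC(=O)/C=C/c1ccc(OCc2ccccc2)cc1
A2 | alternative 1 | ethyl (2S,3R)-3-[4-(benzyloxy)phenyl]-2,3-dihydroxypropanoate | O[C@H](C(=O)OCC)[C@H](O)c1ccc(OCc2ccccc2)cc1
A3 | alternative 1 | ethyl (2R,3R)-3-[4-(benzyloxy)phenyl]-2-{4-[7-(benzyloxy)-5-hydroxy-4-oxo-4H-chromen-2-yl]-2,6-dimethoxyphenoxy}-3-hydroxypropanoate (erythro) | COc1cc(-c2cc(=O)c3c(O)cc(OCc4ccccc4)cc3o2)cc(OC)c1O[C@@H](C(=O)OCC)[C@H](O)c1ccc(OCc2ccccc2)cc1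
A4 | alternative 2 | (S)-4-benzyl-3-({4-[7-(benzyloxy)-5-hydroxy-4-oxo-4H-chromen-2-yl]-2,6-dimethoxyphenoxy}acetyl)oxazolidin-2-one | COc1cc(-c2cc(=O)c3c(O)cc(OCc4ccccc4)cc3o2)cc(OC)c1OCC(=O)N1C(=O)OC[C@@H]1Cc1ccccc1
A5 | alternative 2 | 4-(benzyloxy)benzaldehyde | O=Cc1ccc(OCc2ccccc2)cc1
A6 | alternative 2 | (2S,3R)-syn aldol adduct on the (S)-4-benzyloxazolidin-2-one | COc1cc(-c2cc(=O)c3c(O)cc(OCc4ccccc4)cc3o2)cc(OC)c1O[C@H](C(=O)N1C(=O)OC[C@@H]1Cc1ccccc1)[C@H](O)c1ccc(OCc2ccccc2)cc1
A7 | alternative 3 | p-coumaryl alcohol [(E)-4-(3-hydroxyprop-1-enyl)phenol] | OC/C=C/c1ccc(O)cc1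
A8 | alternative 3 | racemic 8-O-4' quinone methide | COc1cc(-c2cc(=O)c3c(O)cc(O)cc3o2)cc(OC)c1OC(CO)C=C1C=CC(=O)C=C1
A9 | alternative 3 | mixture of all four stereoisomers of the constitution of 16 | COc1cc(-c2cc(=O)c3c(O)cc(O)cc3o2)cc(OC)c1OC(CO)C(O)c1ccc(O)cc1
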